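**Retrosynthetic overview**

1. Ring A (the chloro-hydroxy-quinone) is unmasked last: the target comes from a 2-alkyl-4-chloro-5-methylresorcinol, whose only free ring C–H lies para to one hydroxyl, by phenol oxidation after MOM removal.
2. Key disconnection: the side-chain bond between the methyl-bearing alkene carbon C3' and the carbinol carbon C4' of the unit ArCH2(C1')–CH(C2')=C(CH3)(C3')–CH(OH)(C4')–CH2(C5')–ring B. It is made by one-pot alkyne hydrozirconation, Zr-to-Zn exchange and ligand-controlled addition to a keto aldehyde.
3. Enabling feature: the E-trisubstituted C2'=C3' alkene carries its methyl on C3' and has only CH2 groups on both flanks (benzylic C1', and C5' on the quaternary carbon of ring B). This is the exact retron of a methyl-capped but-2-ynyl arene plus a CH2CHO group, and the ring B ketone needs no protection.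
4. Fragments: the alkyne from orcinol (MOM protection, lithiation between the two oxygens and propargylation, chlorination); the keto aldehyde from 3,4-dimethylanisole (Birch reduction, enantioselective isomerisation to (R)-3,4-dimethylcyclohexenone, vinyl cuprate addition anti to the C4 methyl with enolate methylation, hydroboration, oxidation).
5. No ring is built: ring B is the dearomatised anisole ring (formed first) and ring A is the orcinol ring, oxidised to the quinone in the last step.

Key step: step 10

Assumption: the sense of induction of the chiral amine catalyst (step 3) and of the amino thiol ligand (step 10) is assigned by analogy with simple substrates; the pseudoenantiomeric catalyst or the antipodal ligand would be used if the opposite sense were found.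

**Route**

Step 1
Reactants: 1 3,4-dimethylanisole
Product: 2 1-methoxy-4,5-dimethylcyclohexa-1,4-diene
Conditions: Li, liq. NH3, THF, t-BuOH, −78 → −33 °C; H2O
Reagents that add atoms: none
Why: Birch reduction, in which protonation ortho and meta to the methoxy group should leave the methoxy and both methyl groups on sp2 carbons and give the 1,4-diene with a tetrasubstituted alkene.

Step 2
Reactants: 2 1-methoxy-4,5-dimethylcyclohexa-1,4-diene
Product: 3 3,4-dimethylcyclohex-3-en-1-one
Conditions: oxalic acid (cat.), MeOH/H2O, rt
Reagents that add atoms: water O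
Why: Enol ether hydrolysis under weak acid should release the ketone without moving the tetrasubstituted alkene into conjugation.

Step 3
Reactants: 3 3,4-dimethylcyclohex-3-en-1-one
Product: 4 (R)-3,4-dimethylcyclohex-2-en-1-one
Conditions: 9-amino-9-deoxy-epi-cinchona primary amine catalyst (10 mol%), carboxylic acid co-catalyst (20 mol%), toluene, −25 °C
Reagents that add atoms: none
Why: Amine-catalysed enantioselective alkene isomerisation (iminium ion, then dienamine, then catalyst-directed protonation at C4) should move the alkene into conjugation and set the C4 stereocentre as R under catalyst control.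

Step 4
Reactants: 4 (R)-3,4-dimethylcyclohex-2-en-1-one
Product: 7 (2R,3S,4R)-2,3,4-trimethyl-3-vinylcyclohexan-1-one, via bromomagnesium enolate 5 (not isolated), via C2-epimeric ketone mixture 6 (not isolated)
Conditions: CH2=CHMgBr (2.2 equiv), CuBr·SMe2 (1.1 equiv), THF, −78 → −20 °C; MeI, DMPU, −20 °C → rt; crude product, NaOMe (cat.), MeOH, rt
Reagents that add atoms: vinylmagnesium bromide C=C[Mg]Br; iodomethane CI
Why: Cuprate conjugate addition with enolate trapping: allylic 1,2-strain holds the C4 methyl pseudoaxial so the vinyl group should add to the opposite face and set the quaternary C3, the regiodefined enolate is C-methylated at C2, and base equilibration should converge C2 on the epimer with both secondary methyl groups equatorial (2R).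

Step 5
Reactants: 7 (2R,3S,4R)-2,3,4-trimethyl-3-vinylcyclohexan-1-one
Product: 9 (2R,3S,4R)-3-(2-hydroxyethyl)-2,3,4-trimethylcyclohexan-1-ol (both C1 epimers), via bis(9-BBN) adduct 8 (not isolated)
Conditions: 9-BBN (3 equiv), THF, 65 °C; NaOH, H2O2, 0 °C → rt
Reagents that add atoms: hydrogen peroxide OO
Why: Anti-Markovnikov hydroboration–oxidation should place boron on the terminal vinyl carbon away from the quaternary centre; the concurrent ketone reduction by excess borane is harmless because both carbinols are oxidised in step 6.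

Step 6
Reactants: 9 (2R,3S,4R)-3-(2-hydroxyethyl)-2,3,4-trimethylcyclohexan-1-ol
Product: 11 2-[(1S,2R,6R)-1,2,6-trimethyl-3-oxocyclohexyl]acetaldehyde, via bis(alkoxysulfonium) dichloride 10 (not isolated)
Conditions: (COCl)2, DMSO, CH2Cl2, −78 °C; Et3N, −78 → 0 °C
Reagents that add atoms: none
Why: Swern oxidation activates both carbinols before base is added, so aldehyde and ketone should form together without a bridged lactol being intercepted, and C2 already sits in its thermodynamic configuration.

Step 7
Reactants: 12 orcinol (5-methylbenzene-1,3-diol)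
Product: 13 1,3-bis(methoxymethoxy)-5-methylbenzene
Conditions: MOMCl (3 equiv), iPr2NEt (4 equiv), CH2Cl2, 0 °C → rt
Reagents that add atoms: chloromethyl methyl ether COCCl
Why: O-Alkylation of both phenols gives acetal ethers that direct the next metalation and are removable without protic acid.

Step 8
Reactants: 13 1,3-bis(methoxymethoxy)-5-methylbenzene
Product: 15 2-(but-2-yn-1-yl)-1,3-bis(methoxymethoxy)-5-methylbenzene, via aryllithium 14 (not isolated)
Conditions: n-BuLi (1.1 equiv), THF, 0 °C; 1-bromobut-2-yne (1.3 equiv), −78 °C → rt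
Reagents that add atoms: 1-bromobut-2-yne CC#CCBr
Why: Directed ortho-metalation should occur at the carbon flanked by both OMOM groups, and SN2 alkylation at the primary propargylic bromide is favoured because the methyl cap on the alkyne hinders SN2′ attack.

Step 9
Reactants: 15 2-(but-2-yn-1-yl)-1,3-bis(methoxymethoxy)-5-methylbenzene
Product: 16 2-(but-2-yn-1-yl)-4-chloro-1,3-bis(methoxymethoxy)-5-methylbenzene
Conditions: NCS (1.0 equiv), DMF, 0 °C → rt
Reagents that add atoms: N-chlorosuccinimide O=C1CCC(=O)N1Cl
Why: Electrophilic aromatic chlorination; the two free ring positions are equivalent by symmetry and each is ortho/para to the two oxygens, so monochlorination should give one regioisomer while the internal alkyne stays inert.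

Step 10
Reactants: 16 2-(but-2-yn-1-yl)-4-chloro-1,3-bis(methoxymethoxy)-5-methylbenzene, 11 2-[(1S,2R,6R)-1,2,6-trimethyl-3-oxocyclohexyl]acetaldehyde
Product: 19 (2R,3S,4R)-3-[(2S,3E)-5-[3-chloro-2,6-bis(methoxymethoxy)-4-methylphenyl]-2-hydroxy-3-methylpent-3-en-1-yl]-2,3,4-trimethylcyclohexan-1-one, via (E)-alkenyl-ZrCp2Cl 17 (not isolated), via (E)-alkenyl-ZnMe 18 (not isolated)
Conditions: 16 (1.5 equiv), Cp2Zr(H)Cl (1.6 equiv), THF, 50 °C; then 16 (0.15 equiv); evaporate, toluene; Me2Zn (1.5 equiv), −65 °C; (S)-2-[1-(dimethylamino)ethyl]benzenethiol (10 mol%), 11 (1.0 equiv), −30 → 0 °C; aq. NH4Cl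
Reagents that add atoms: none
Why: Syn-hydrozirconation of the but-2-ynyl group of 16, equilibrated by the slight excess of Zr–H, should place zirconium on the methyl-bearing alkyne carbon (the smaller terminus) and give the E-alkenylzirconocene 17; Zr-to-Zn exchange with Me2Zn proceeds with retention to 18, whose ligand-bound form adds to the aldehyde of 11 and forges the bond between the methyl-bearing alkene carbon and the carbinol carbon. The closest known reaction type is the one-pot hydrozirconation, zinc transmetalation and amino thiol-catalysed asymmetric 1,2-addition of alkenylzinc reagents to aldehydes. No ring is closed. The E geometry of the trisubstituted alkene follows from syn addition of Zr–H and stereoretentive transmetalation, and the new (S)-carbinol centre is set by the chiral zinc amino thiolate, which should deliver the alkenyl group to the Re face of the aldehyde; the quaternary β-carbon of 11 offers little 1,3-induction, so reagent control is expected to dominate. The step needs regioselective hydrometalation (secured by the CH3 versus ArCH2 size difference and thermodynamic equilibration), chemoselectivity for the aldehyde over the ring ketone (alkenylzinc reagents should not add to a hindered α-branched ketone at low temperature, and the aryl chloride and MOM ethers are inert) and facial selectivity (secured by the ligand). The residual Zr–H is consumed by a small second portion of 16 before 11 is added, so that the aldehyde is not reduced.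

Step 11
Reactants: 19 (2R,3S,4R)-3-[(2S,3E)-5-[3-chloro-2,6-bis(methoxymethoxy)-4-methylphenyl]-2-hydroxy-3-methylpent-3-en-1-yl]-2,3,4-trimethylcyclohexan-1-one
Product: 21 4-chloro-2-[(2E,4S)-4-hydroxy-3-methyl-5-[(1S,2R,6R)-1,2,6-trimethyl-3-oxocyclohexyl]pent-2-en-1-yl]-5-methylbenzene-1,3-diol, via tris(trimethylsilyl) ether 20 (not isolated)
Conditions: TMSOTf (5 equiv), 2,2'-bipyridyl (7 equiv), MeCN, 0 °C → rt; then H2O, aq. citric acid, THF, rt
Reagents that add atoms: none
Why: Buffered silyl triflate-mediated acetal cleavage should turn the aryl MOM ethers into aryl silyl ethers (and silylate the carbinol), all hydrolysed on aqueous work-up, which avoids the protic acid that could ionise the allylic alcohol or close a chroman onto the alkene.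

Step 12
Reactants: 21 4-chloro-2-[(2E,4S)-4-hydroxy-3-methyl-5-[(1S,2R,6R)-1,2,6-trimethyl-3-oxocyclohexyl]pent-2-en-1-yl]-5-methylbenzene-1,3-diol
Product: 22 5-chloro-2-hydroxy-3-[(2E,4S)-4-hydroxy-3-methyl-5-[(1S,2R,6R)-1,2,6-trimethyl-3-oxocyclohexyl]pent-2-en-1-yl]-6-methylcyclohexa-2,5-diene-1,4-dione (CNP0469571.1)
Conditions: (KSO3)2NO (3 equiv), aq. KH2PO4 (pH 6)/acetone, 0 °C → rt
Reagents that add atoms: potassium nitrosodisulfonate [K+].[K+].[O]N(S(=O)(=O)[O-])S(=O)(=O)[O-]
Why: Teuber oxidation: the aryloxy radical should be trapped by a second nitroxyl radical at the only free ring carbon, para to the hydroxyl next to chlorine, and loss of imidodisulfonate gives the p-quinone with the other hydroxyl retained, while the alcohol, alkene and ketone are inert to the reagent.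

**Compound list**

1 | 3,4-dimethylanisole | COc1ccc(C)c(C)c1 | starting material
2 | 1-methoxy-4,5-dimethylcyclohexa-1,4-diene | COC1=CCC(C)=C(C)C1 | intermediate
3 | 3,4-dimethylcyclohex-3-en-1-one | CC1=C(C)CC(=O)CC1 | intermediate
4 | (R)-3,4-dimethylcyclohex-2-en-1-one | C[C@@H]1CCC(=O)C=C1C | intermediate
5 | bromomagnesium enolate of the 3-vinyl conjugate adduct (vinyl trans to the C4 methyl) | C=C[C@@]1(C)[C@H](C)CCC(O[Mg]Br)=C1 | intermediate (not isolated)
6 | (3S,4R)-2,3,4-trimethyl-3-vinylcyclohexan-1-one, both C2 epimers | C=C[C@@]1(C)[C@H](C)CCC(=O)C1C | intermediate (not isolated)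
7 | (2R,3S,4R)-2,3,4-trimethyl-3-vinylcyclohexan-1-one | C=C[C@@]1(C)[C@H](C)CCC(=O)[C@@H]1C | intermediate
8 | bis(9-BBN) adduct (B-alkyl on the side chain, B–O on the ring carbinol) | B1(CC[C@@]2(C)[C@H](C)CCC(OB3C4CCCC3CCC4)[C@@H]2C)C2CCCC1CCC2 | intermediate (not isolated)
9 | (2R,3S,4R)-3-(2-hydroxyethyl)-2,3,4-trimethylcyclohexan-1-ol, both C1 epimers | OCC[C@@]1(C)[C@H](C)CCC(O)[C@@H]1C | intermediate
10 | bis(alkoxysulfonium) dichloride of 9 | C[S+](C)OCC[C@@]1(C)[C@H](C)CCC(O[S+](C)C)[C@@H]1C.[Cl-].[Cl-] | intermediate (not isolated)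
11 | 2-[(1S,2R,6R)-1,2,6-trimethyl-3-oxocyclohexyl]acetaldehyde | O=CC[C@@]1(C)[C@H](C)CCC(=O)[C@@H]1C | intermediate
12 | orcinol (5-methylbenzene-1,3-diol) | Cc1cc(O)cc(O)c1 | starting material
13 | 1,3-bis(methoxymethoxy)-5-methylbenzene | COCOc1cc(C)cc(OCOC)c1 | intermediate
14 | 2,6-bis(methoxymethoxy)-4-methylphenyllithium | [Li]c1c(OCOC)cc(C)cc1OCOC | intermediate (not isolated)
15 | 2-(but-2-yn-1-yl)-1,3-bis(methoxymethoxy)-5-methylbenzene | CC#CCc1c(OCOC)cc(C)cc1OCOC | intermediate
16 | 2-(but-2-yn-1-yl)-4-chloro-1,3-bis(methoxymethoxy)-5-methylbenzene | CC#CCc1c(OCOC)cc(C)c(Cl)c1OCOC | intermediate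
17 | (E)-alkenylzirconocene chloride, Zr on the methyl-bearing carbon | C/C(=C\Cc1c(OCOC)cc(C)c(Cl)c1OCOC)[Zr](Cl)(C1C=CC=C1)C1C=CC=C1 | intermediate (not isolated)
18 | (E)-alkenyl(methyl)zinc | C/C(=C\Cc1c(OCOC)cc(C)c(Cl)c1OCOC)[Zn]C | intermediate (not isolated)
19 | (2R,3S,4R)-3-[(2S,3E)-5-[3-chloro-2,6-bis(methoxymethoxy)-4-methylphenyl]-2-hydroxy-3-methylpent-3-en-1-yl]-2,3,4-trimethylcyclohexan-1-one | COCOc1cc(C)c(Cl)c(OCOC)c1C/C=C(\C)[C@@H](O)C[C@@]2(C)[C@H](C)CCC(=O)[C@@H]2C | intermediate
20 | tris(trimethylsilyl) ether of 21 | C[Si](C)(C)Oc1cc(C)c(Cl)c(O[Si](C)(C)C)c1C/C=C(\C)[C@@H](O[Si](C)(C)C)C[C@@]2(C)[C@H](C)CCC(=O)[C@@H]2C | intermediate (not isolated)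
21 | 4-chloro-2-[(2E,4S)-4-hydroxy-3-methyl-5-[(1S,2R,6R)-1,2,6-trimethyl-3-oxocyclohexyl]pent-2-en-1-yl]-5-methylbenzene-1,3-diol | Oc1cc(C)c(Cl)c(O)c1C/C=C(\C)[C@@H](O)C[C@@]2(C)[C@H](C)CCC(=O)[C@@H]2C | intermediate
22 | 5-chloro-2-hydroxy-3-[(2E,4S)-4-hydroxy-3-methyl-5-[(1S,2R,6R)-1,2,6-trimethyl-3-oxocyclohexyl]pent-2-en-1-yl]-6-methylcyclohexa-2,5-diene-1,4-dione | CC1=C(Cl)C(=O)C(C/C=C(\C)[C@@H](O)C[C@@]2(C)[C@H](C)CCC(=O)[C@@H]2C)=C(O)C1=O | target

**Step count and risks**

Total step count: 12. Longest linear sequence: 9 steps (steps 1–6, then 10–12); the alkyne branch (steps 7–9) has 3 steps.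

Steps most likely to fail:

Step 10. The hydrozirconation may lose regiocontrol if an ortho OMOM oxygen chelates zirconium and holds it on the benzylic-side carbon. The ligand may also fail to override the facial preference of the unbranched aldehyde, and the keto aldehyde may be partly consumed by reduction or intramolecular aldol reaction. The fallback separates the events. It sets out from 16, which is hydrozirconated with excess Cp2Zr(H)Cl in THF at 50 °C and treated with iodine to give (E)-2-(3-iodobut-2-en-1-yl)-4-chloro-1,3-bis(methoxymethoxy)-5-methylbenzene F1, freed from its regioisomer by chromatography. F1 is then joined to 11 by a Nozaki–Hiyama–Kishi coupling (NiCl2 cat., CrCl2, chiral oxazoline sulfonamide ligand, MeCN or DMSO, rt), a reaction that tolerates the ketone, and the route is rejoined at 19.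

Step 3. The isomerisation may be slow for a tetrasubstituted β,γ-alkene, or the protonation may be insufficiently face-selective. The fallback sets out from 3, which is isomerised with DBU to racemic 3,4-dimethylcyclohex-2-en-1-one F2. Lithiated (S)-N,S-dimethyl-S-phenylsulfoximine is added to the carbonyl group, and the diastereomeric β-hydroxysulfoximine derived from the R enone, F3, is separated by chromatography. Thermolysis of F3 in toluene at reflux releases the enone, and the route is rejoined at 4.

Step 12. The chlorinated resorcinol may be oxidised sluggishly, or the hydroxyquinone may be degraded by further oxidation or by attack at the chlorine-bearing quinone carbon. The fallback sets out from 21 and brings in the oxygen as carbon first. Magnesium-mediated ortho-formylation (MgCl2, Et3N, paraformaldehyde, MeCN) at the single free ring position gives 3-chloro-4,6-dihydroxy-5-[(2E,4S)-4-hydroxy-3-methyl-5-[(1S,2R,6R)-1,2,6-trimethyl-3-oxocyclohexyl]pent-2-en-1-yl]-2-methylbenzaldehyde F4. Dakin oxidation (H2O2, aq. NaHCO3, THF, 0 °C) converts F4 into 5-chloro-6-methyl-3-[(2E,4S)-4-hydroxy-3-methyl-5-[(1S,2R,6R)-1,2,6-trimethyl-3-oxocyclohexyl]pent-2-en-1-yl]benzene-1,2,4-triol F5, which is oxidised by air to the quinone, and the route is rejoined at 22.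

Further compounds

F1 | step 10 | (E)-2-(3-iodobut-2-en-1-yl)-4-chloro-1,3-bis(methoxymethoxy)-5-methylbenzene | C/C(I)=C\Cc1c(OCOC)cc(C)c(Cl)c1OCOC
F2 | step 3 | racemic 3,4-dimethylcyclohex-2-en-1-one | CC1CCC(=O)C=C1C
F3 | step 3 | (4R)-3,4-dimethyl-1-{[(S)-N-methyl-S-phenylsulfonimidoyl]methyl}cyclohex-2-en-1-ol (carbinol configuration not assigned) | C[C@@H]1CCC(O)(C[S@@](=O)(=NC)c2ccccc2)C=C1C
F4 | step 12 | 3-chloro-4,6-dihydroxy-5-[(2E,4S)-4-hydroxy-3-methyl-5-[(1S,2R,6R)-1,2,6-trimethyl-3-oxocyclohexyl]pent-2-en-1-yl]-2-methylbenzaldehyde | O=Cc1c(O)c(C/C=C(\C)[C@@H](O)C[C@@]2(C)[C@H](C)CCC(=O)[C@@H]2C)c(O)c(Cl)c1C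
F5 | step 12 | 5-chloro-6-methyl-3-[(2E,4S)-4-hydroxy-3-methyl-5-[(1S,2R,6R)-1,2,6-trimethyl-3-oxocyclohexyl]pent-2-en-1-yl]benzene-1,2,4-triol | Oc1c(O)c(C/C=C(\C)[C@@H](O)C[C@@]2(C)[C@H](C)CCC(=O)[C@@H]2C)c(O)c(Cl)c1C
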